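## Retrosynthetic overview

1. Target 31 ← bis-silyl ester 30 ← 8S-alcohol 27: Mitsunobu inversion at C8 with (R)-2-methylbutanoic acid, then desilylation.
2. 27 ← bromo-aldehyde 25 by a ring-closing chromium allylation that forms C7–C8. It closes the ten-membered carbocycle last, sets C7 and C8, and unveils the α-methylene lactone.
3. Enabling feature: the C8 carbinol is homoallylic to the exocyclic C11=C13 methylene through C7, and the lactone oxygen sits on C6. The five-membered lactone ring (O–C6–C7–C11–C12) can therefore be carried as a 3-(bromomethyl)butenolide whose C13–C11=C7 unit is the allyl donor; the cis C4=C5 bond and the trans C1–C10 oxirane bend the C5–C9 tether toward C7.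
4. 25 ← butenolide by acrylate ring-closing metathesis ← C3–C4 union of Z-alkenyl iodide 16 (C4–C7, C15) with epoxy aldehyde 8 (C8–C10, C14, C1–C3) by asymmetric chromium/nickel alkenylation.
5. Ring order: oxirane (step 3) → butenolide (step 13) → ten-membered ring (step 16). 8 comes from but-3-yn-1-ol, 16 from silyl propargyl ether 9 and acrolein.

Key step: step 16

Remark: target numbering is used for all intermediates (C1–C10 ring carbons, C11/C12/C13 lactone α-carbon, carbonyl and methylene, C14 methyl, C15 hydroxymethyl; target = 1R,3S,6R,7R,8R,10R,4Z with an (R)-2-methylbutanoate). The chromium allylation is assumed to follow the closed chair model and place the new C8 oxygen α (8S), so the ester is introduced with inversion.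

## Route

Step 1
Reactants: 1 but-3-yn-1-ol
Product: 2 1-[(but-3-yn-1-yloxy)methyl]-4-methoxybenzene
Conditions: NaH, 4-methoxybenzyl chloride, Bu4NI (cat.), THF–DMF, 0 °C to rt
Reagents that add atoms: 4-methoxybenzyl chloride, COc1ccc(CCl)cc1
Why: Williamson etherification of the primary alkoxide with the benzylic chloride; the PMB group is the only protecting group here that can later be removed oxidatively beside silyl ethers, an oxirane and an allylic bromide.

Step 2
Reactants: 2 1-[(but-3-yn-1-yloxy)methyl]-4-methoxybenzene; 3 oxirane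
Product: 6 (E)-6-[(4-methoxybenzyl)oxy]-4-methylhex-3-en-1-ol, via alkenyldimethylalane 4 (not isolated), via lithium alkenylaluminate 5 (not isolated)
Conditions: Me3Al, Cp2ZrCl2 (25 mol %), CH2Cl2, 0 °C to rt; volatiles removed; n-BuLi, hexane–THF, −78 °C; oxirane, −78 °C to rt; H2O
Reagents that add atoms: trimethylaluminium, C[Al](C)C
Why: Zirconium-catalysed syn-carboalumination (Negishi) puts methyl (C14) and aluminium cis on the terminal alkyne, and the derived aluminate opens oxirane with retention, which fixes the E-trisubstituted C1=C10 alkene and adds C2–C3.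

Step 3
Reactants: 6 (E)-6-[(4-methoxybenzyl)oxy]-4-methylhex-3-en-1-ol
Product: 7 2-[(2R,3R)-3-{2-[(4-methoxybenzyl)oxy]ethyl}-3-methyloxiran-2-yl]ethan-1-ol
Conditions: D-fructose-derived Shi ketone (30 mol %), KHSO5 (as 2KHSO5·KHSO4·K2SO4), K2CO3, Bu4NHSO4 (cat.), aq. Na2B4O7–Na2EDTA buffer, MeCN–CH2(OMe)2, 0 °C
Reagents that add atoms: potassium peroxymonosulfate, [K+].[O-]S(=O)(=O)OO
Why: Shi asymmetric epoxidation of the only alkene present; the spiro transition state of the D-fructose-derived dioxirane gives the R,R-oxirane from an E-trisubstituted alkene, which sets C1 and C10.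

Step 4
Reactants: 7 2-[(2R,3R)-3-{2-[(4-methoxybenzyl)oxy]ethyl}-3-methyloxiran-2-yl]ethan-1-ol
Product: 8 2-[(2R,3R)-3-{2-[(4-methoxybenzyl)oxy]ethyl}-3-methyloxiran-2-yl]acetaldehyde
Conditions: Dess–Martin periodinane, NaHCO3, CH2Cl2, 0 °C; used without chromatography
Reagents that add atoms: none
Why: Dess–Martin oxidation under buffered, non-basic conditions gives the β,γ-epoxy aldehyde without β-elimination of the oxirane.

Step 5
Reactants: 9 tert-butyldimethyl(prop-2-yn-1-yloxy)silane; 10 acrolein
Product: 12 rac-6-[(tert-butyldimethylsilyl)oxy]hex-1-en-4-yn-3-ol, via lithium acetylide 11 (not isolated)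
Conditions: n-BuLi, THF, −78 °C; acrolein, −78 °C; H2O
Reagents that add atoms: none
Why: 1,2-addition of the lithium acetylide to acrolein at low temperature gives the racemic alkynyl vinyl carbinol (C15–C4–C5–C6–C7).

Step 6
Reactants: 12 rac-6-[(tert-butyldimethylsilyl)oxy]hex-1-en-4-yn-3-ol
Product: 13 (3S)-6-[(tert-butyldimethylsilyl)oxy]hex-1-en-4-yn-3-ol
Conditions: Ti(OiPr)4 (10 mol %), L-(+)-diisopropyl tartrate (15 mol %), t-BuOOH (0.6 equiv), 4 Å molecular sieves, CH2Cl2, −20 °C
Reagents that add atoms: none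
Why: Sharpless kinetic resolution: with L-(+)-tartrate the enantiomer whose carbinol substituent lies opposite to the face of oxygen delivery (here the R alcohol) is epoxidised at its vinyl group, and the S alcohol, which carries the C6 configuration of the target, is recovered.

Step 7
Reactants: 13 (3S)-6-[(tert-butyldimethylsilyl)oxy]hex-1-en-4-yn-3-ol
Product: 15 (3S,4Z)-6-[(tert-butyldimethylsilyl)oxy]-5-iodohexa-1,4-dien-3-ol, via cyclic alkenylaluminate 14 (not isolated)
Conditions: NaAlH2(OCH2CH2OMe)2, THF, 0 °C; then I2, THF, −78 °C to 0 °C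
Reagents that add atoms: iodine, II
Why: Hydroxyl-directed trans-hydroalumination delivers hydride to the proximal alkyne carbon (C5) and aluminium to C4 inside a five-membered aluminate, so iodinolysis with retention places iodine on C4 cis to C6 and thereby fixes the later cis C3/C6 relationship of the C4=C5 alkene.

Step 8
Reactants: 15 (3S,4Z)-6-[(tert-butyldimethylsilyl)oxy]-5-iodohexa-1,4-dien-3-ol
Product: 16 (3S,4Z)-6-[(tert-butyldimethylsilyl)oxy]-5-iodo-3-[(triethylsilyl)oxy]hexa-1,4-diene
Conditions: Et3SiCl, imidazole, CH2Cl2, 0 °C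
Reagents that add atoms: chlorotriethylsilane, CC[Si](Cl)(CC)CC
Why: Silylation of the secondary alcohol; the triethylsilyl ether can later be cleaved in the presence of the tert-butyldimethylsilyl ethers.

Step 9
Reactants: 16 (3S,4Z)-6-[(tert-butyldimethylsilyl)oxy]-5-iodo-3-[(triethylsilyl)oxy]hexa-1,4-diene; 8 2-[(2R,3R)-3-{2-[(4-methoxybenzyl)oxy]ethyl}-3-methyloxiran-2-yl]acetaldehyde
Product: 18 (1R,3S,6S,10R,4Z)-3-hydroxy seco-chain (C3–OH free; C6–OSiEt3 with vinyl on C6; C15–OTBS; C8–OPMB; 1,10-oxirane), via alkenylchromium dichloride 17 (not isolated)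
Conditions: CrCl2, chiral oxazoline–sulfonamide ligand (the enantiomer that directs Re-face addition), Et3N, NiCl2 (cat.), THF, rt
Reagents that add atoms: none
Why: Nickel-catalysed, chromium-mediated Nozaki–Hiyama–Kishi alkenylation joins C4 to the C3 aldehyde with retention of alkene geometry; the chiral ligand on chromium controls the aldehyde face, and Re-face addition gives 3S.

Step 10
Reactants: 18 (1R,3S,6S,10R,4Z)-3-hydroxy seco-chain
Product: 19 (1R,3S,6S,10R,4Z)-3-O-TBS ether of 18
Conditions: t-BuMe2SiCl, imidazole, DMAP (cat.), DMF, rt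
Reagents that add atoms: tert-butyldimethylsilyl chloride, CC(C)(C)[Si](C)(C)Cl
Why: Silylation of the allylic C3 alcohol under conditions that do not activate the oxirane.

Step 11
Reactants: 19 (1R,3S,6S,10R,4Z)-3-O-TBS ether of 18
Product: 20 (1R,3S,6S,10R,4Z)-6-hydroxy compound (C6–OH free; C3–OTBS; C15–OTBS; C8–OPMB)
Conditions: HF·pyridine, pyridine, THF, 0 °C
Reagents that add atoms: none
Why: A secondary triethylsilyl ether is cleaved much faster than tert-butyldimethylsilyl ethers by buffered HF·pyridine, which also spares the oxirane.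

Step 12
Reactants: 20 (1R,3S,6S,10R,4Z)-6-hydroxy compound; 21 2-(bromomethyl)acrylic acid
Product: 22 (1R,3S,6S,10R,4Z)-6-O-[2-(bromomethyl)acryloyl] ester of 20
Conditions: DCC, DMAP (5 mol %), CH2Cl2, −10 °C
Reagents that add atoms: none
Why: Steglich esterification brings in C11–C13; low DMAP loading and low temperature let acyl transfer outrun attack of DMAP on the allylic bromide.

Step 13
Reactants: 22 (1R,3S,6S,10R,4Z)-6-O-[2-(bromomethyl)acryloyl] ester of 20
Product: 23 (1R,3S,6R,10R,4Z)-3-(bromomethyl)butenolide (ring O–C6–C7=C11–C12; C8–OPMB; C3 and C15 OTBS)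
Conditions: second-generation Hoveyda–Grubbs catalyst RuCl2(H2IMes)(=CH-C6H4-2-OiPr) (5 mol %), CH2Cl2, 40 °C
Reagents that add atoms: none
Why: Ring-closing metathesis: the ruthenium carbene forms at the terminal vinyl group on C6 and closes the five-membered ring onto the 1,1-disubstituted acrylate with loss of ethene, while the trisubstituted C4=C5 bond is inert and no stereocentre is touched.

Step 14
Reactants: 23 (1R,3S,6R,10R,4Z)-3-(bromomethyl)butenolide
Product: 24 (1R,3S,6R,10R,4Z)-8-hydroxy bromomethylbutenolide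
Conditions: DDQ, CH2Cl2–pH 7 phosphate buffer, 0 °C
Reagents that add atoms: none
Why: Oxidative cleavage of the 4-methoxybenzyl ether by DDQ through the benzylic oxocarbenium ion; silyl ethers, oxirane, butenolide and allylic bromide are inert to it.

Step 15
Reactants: 24 (1R,3S,6R,10R,4Z)-8-hydroxy bromomethylbutenolide
Product: 25 (1R,3S,6R,10R,4Z)-seco bromo-aldehyde (C8 aldehyde; 3-(bromomethyl)butenolide)
Conditions: Dess–Martin periodinane, NaHCO3, CH2Cl2, 0 °C; used directly
Reagents that add atoms: none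
Why: Buffered Dess–Martin oxidation gives the β,γ-epoxy aldehyde without base, so neither the oxirane nor the acidic C6–H of the butenolide is disturbed.

Step 16
Reactants: 25 (1R,3S,6R,10R,4Z)-seco bromo-aldehyde
Product: 27 (1R,3S,6R,7R,8S,10R,4Z)-8-hydroxy-3,15-bis-O-TBS germacranolide (ten-membered ring closed; α-methylene lactone), via allylchromium dichloride 26 (not isolated)
Conditions: CrCl2 (10 equiv), THF–DMF, rt, slow addition of 25 (final 0.002 M); H2O
Reagents that add atoms: none
Why: Two equivalents of divalent chromium reduce the allylic C13–Br bond to a σ-allyl complex of trivalent chromium (26), which binds the tethered C8 aldehyde and transfers the allyl group through a six-membered chair transition state (Nozaki–Hiyama–Kishi carbonyl allylation); C7 attacks C8 with allylic transposition, so the endocyclic C7=C11 bond of the butenolide becomes the exocyclic C11=C13 methylene. The closest known reactions are the zinc- or chromium-mediated Barbier allylations of aldehydes with 3-(bromomethyl)butenolides and the intramolecular chromium-mediated 2-(alkoxycarbonyl)allylations that close the ten-membered ring of germacranolides. The ten-membered carbocycle closes in a 10-exo-trig mode at the aldehyde carbon; no other ring is formed, the lactone ring being already in place and only losing its ring double bond. C7 is set by the C6 stereocentre, since C8 adds to the butenolide face opposite the C5 substituent, which is also the only low-strain (trans) fusion of a five- to a ten-membered ring. C8 is set by the chair: the ring-locked allyl geometry (C6 trans to C13) puts C6 anti to the C8–O bond and the tether carbon C9 equatorial, anti to C11, which should give the 8S (8α) alkoxide and is the reason for the inversion in step 17. The step needs γ-attack (C7, not C13), which the cyclic transition state enforces, and ring closure over oligomerisation, which high dilution and the two turn elements of the tether (cis C4=C5, trans C1–C10 oxirane) should secure; divalent chromium leaves the oxirane, silyl ethers and lactone untouched.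

Step 17
Reactants: 27 (1R,3S,6R,7R,8S,10R,4Z)-8-hydroxy-3,15-bis-O-TBS germacranolide; 28 (R)-2-methylbutanoic acid
Product: 30 (1R,3S,6R,7R,8R,10R,4Z)-8-O-[(R)-2-methylbutanoyl]-3,15-bis-O-TBS germacranolide, via alkoxyphosphonium carboxylate 29 (not isolated)
Conditions: PPh3, diisopropyl azodicarboxylate, toluene, 0 °C to rt
Reagents that add atoms: none
Why: Mitsunobu esterification: the carboxylate displaces the alkoxyphosphonium group by SN2 and so inverts C8 from S to R, while the α-stereocentre of the acid is not enolised under these neutral conditions.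

Step 18
Reactants: 30 (1R,3S,6R,7R,8R,10R,4Z)-8-O-[(R)-2-methylbutanoyl]-3,15-bis-O-TBS germacranolide
Product: 31 CNP0267576.1
Conditions: HF·pyridine, pyridine, THF, 0 °C to rt
Reagents that add atoms: none
Why: Fluoride cleaves both silyl ethers; buffered HF·pyridine is non-basic, so no isomerisation of the methylene lactone and no acyl migration is expected, and it is mild enough for the oxirane.

## Compound list

1 | but-3-yn-1-ol | C#CCCO | starting material
2 | 1-[(but-3-yn-1-yloxy)methyl]-4-methoxybenzene | C#CCCOCc1ccc(OC)cc1 | intermediate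
3 | oxirane | C1CO1 | starting material
4 | (E)-{4-[(4-methoxybenzyl)oxy]-2-methylbut-1-en-1-yl}dimethylalane | C[Al](C)/C=C(\C)CCOCc1ccc(OC)cc1 | intermediate (not isolated)
5 | lithium (E)-butyl{4-[(4-methoxybenzyl)oxy]-2-methylbut-1-en-1-yl}dimethylaluminate | [Li+].CCCC[Al-](C)(C)/C=C(\C)CCOCc1ccc(OC)cc1 | intermediate (not isolated)
6 | (E)-6-[(4-methoxybenzyl)oxy]-4-methylhex-3-en-1-ol | OCC/C=C(\C)CCOCc1ccc(OC)cc1 | intermediate
7 | 2-[(2R,3R)-3-{2-[(4-methoxybenzyl)oxy]ethyl}-3-methyloxiran-2-yl]ethan-1-ol | OCC[C@H]1O[C@]1(C)CCOCc2ccc(OC)cc2 | intermediate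
8 | 2-[(2R,3R)-3-{2-[(4-methoxybenzyl)oxy]ethyl}-3-methyloxiran-2-yl]acetaldehyde | O=CC[C@H]1O[C@]1(C)CCOCc2ccc(OC)cc2 | intermediate
9 | tert-butyldimethyl(prop-2-yn-1-yloxy)silane | C#CCO[Si](C)(C)C(C)(C)C | starting material
10 | acrolein | C=CC=O | starting material
11 | {3-[(tert-butyldimethylsilyl)oxy]prop-1-yn-1-yl}lithium | [Li]C#CCO[Si](C)(C)C(C)(C)C | intermediate (not isolated)
12 | rac-6-[(tert-butyldimethylsilyl)oxy]hex-1-en-4-yn-3-ol | C=CC(O)C#CCO[Si](C)(C)C(C)(C)C | intermediate
13 | (3S)-6-[(tert-butyldimethylsilyl)oxy]hex-1-en-4-yn-3-ol | C=C[C@H](O)C#CCO[Si](C)(C)C(C)(C)C | intermediate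
14 | sodium (5S)-3-{[(tert-butyldimethylsilyl)oxy]methyl}-2,2-bis(2-methoxyethoxy)-5-vinyl-2,5-dihydro-1,2-oxaaluminol-2-uide | [Na+].C=C[C@H]1C=C(CO[Si](C)(C)C(C)(C)C)[Al-](OCCOC)(OCCOC)O1 | intermediate (not isolated)
15 | (3S,4Z)-6-[(tert-butyldimethylsilyl)oxy]-5-iodohexa-1,4-dien-3-ol | C=C[C@H](O)/C=C(\I)CO[Si](C)(C)C(C)(C)C | intermediate
16 | (3S,4Z)-6-[(tert-butyldimethylsilyl)oxy]-5-iodo-3-[(triethylsilyl)oxy]hexa-1,4-diene | C=C[C@H](O[Si](CC)(CC)CC)/C=C(\I)CO[Si](C)(C)C(C)(C)C | intermediate
17 | alkenylchromium dichloride from 16 (chromium in place of iodine on C4; ancillary ligand not drawn) | C=C[C@H](O[Si](CC)(CC)CC)/C=C(\[Cr](Cl)Cl)CO[Si](C)(C)C(C)(C)C | intermediate (not isolated)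
18 | (1R,3S,6S,10R,4Z)-3-hydroxy seco-chain: C3–OH, C6–OSiEt3 and vinyl on C6, C15–OTBS, C8–OPMB, 1,10-oxirane | C=C[C@H](O[Si](CC)(CC)CC)/C=C(/CO[Si](C)(C)C(C)(C)C)[C@@H](O)C[C@H]1O[C@]1(C)CCOCc2ccc(OC)cc2 | intermediate
19 | 3-O-TBS ether of 18 | C=C[C@H](O[Si](CC)(CC)CC)/C=C(/CO[Si](C)(C)C(C)(C)C)[C@@H](O[Si](C)(C)C(C)(C)C)C[C@H]1O[C@]1(C)CCOCc2ccc(OC)cc2 | intermediate
20 | (1R,3S,6S,10R,4Z)-6-hydroxy compound (C6–OH free, C3 and C15 OTBS, C8–OPMB) | C=C[C@H](O)/C=C(/CO[Si](C)(C)C(C)(C)C)[C@@H](O[Si](C)(C)C(C)(C)C)C[C@H]1O[C@]1(C)CCOCc2ccc(OC)cc2 | intermediate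
21 | 2-(bromomethyl)acrylic acid | OC(=O)C(=C)CBr | starting material
22 | 6-O-[2-(bromomethyl)acryloyl] ester of 20 | C=C[C@H](OC(=O)C(=C)CBr)/C=C(/CO[Si](C)(C)C(C)(C)C)[C@@H](O[Si](C)(C)C(C)(C)C)C[C@H]1O[C@]1(C)CCOCc2ccc(OC)cc2 | intermediate
23 | (1R,3S,6R,10R,4Z)-3-(bromomethyl)butenolide with C8–OPMB | O=C1O[C@H](/C=C(/CO[Si](C)(C)C(C)(C)C)[C@@H](O[Si](C)(C)C(C)(C)C)C[C@H]2O[C@]2(C)CCOCc3ccc(OC)cc3)C=C1CBr | intermediate
24 | (1R,3S,6R,10R,4Z)-8-hydroxy bromomethylbutenolide | O=C1O[C@H](/C=C(/CO[Si](C)(C)C(C)(C)C)[C@@H](O[Si](C)(C)C(C)(C)C)C[C@H]2O[C@]2(C)CCO)C=C1CBr | intermediate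
25 | (1R,3S,6R,10R,4Z)-seco bromo-aldehyde | O=C1O[C@H](/C=C(/CO[Si](C)(C)C(C)(C)C)[C@@H](O[Si](C)(C)C(C)(C)C)C[C@H]2O[C@]2(C)CC=O)C=C1CBr | intermediate
26 | allylchromium dichloride from 25 (chromium in place of bromine on C13; solvent ligands not drawn) | O=C1O[C@H](/C=C(/CO[Si](C)(C)C(C)(C)C)[C@@H](O[Si](C)(C)C(C)(C)C)C[C@H]2O[C@]2(C)CC=O)C=C1C[Cr](Cl)Cl | intermediate (not isolated)
27 | (1R,3S,6R,7R,8S,10R,4Z)-8-hydroxy-3,15-bis-O-TBS germacranolide | C=C1C(=O)O[C@@H]2/C=C(/CO[Si](C)(C)C(C)(C)C)[C@@H](O[Si](C)(C)C(C)(C)C)C[C@H]3O[C@]3(C)C[C@H](O)[C@@H]12 | intermediate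
28 | (R)-2-methylbutanoic acid | CC[C@@H](C)C(O)=O | starting material
29 | 8-O-triphenylphosphonium derivative of 27 as its (R)-2-methylbutanoate salt | C=C1C(=O)O[C@@H]2/C=C(/CO[Si](C)(C)C(C)(C)C)[C@@H](O[Si](C)(C)C(C)(C)C)C[C@H]3O[C@]3(C)C[C@H](O[P+](c4ccccc4)(c4ccccc4)c4ccccc4)[C@@H]12.CC[C@@H](C)C([O-])=O | intermediate (not isolated)
30 | (1R,3S,6R,7R,8R,10R,4Z)-8-O-[(R)-2-methylbutanoyl]-3,15-bis-O-TBS germacranolide | C=C1C(=O)O[C@@H]2/C=C(/CO[Si](C)(C)C(C)(C)C)[C@@H](O[Si](C)(C)C(C)(C)C)C[C@H]3O[C@]3(C)C[C@@H](OC(=O)[C@H](C)CC)[C@@H]12 | intermediate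
31 | CNP0267576.1 | C=C1C(=O)O[C@@H]2/C=C(/CO)[C@@H](O)C[C@H]3O[C@]3(C)C[C@@H](OC(=O)[C@H](C)CC)[C@@H]12 | target

## Step count and risks

Total steps: 18 (4 + 4 for the two fragments, 10 after their union). Longest linear sequence: 14 steps (steps 1–4 then 9–18; the branch through steps 5–8 is equally long).

Steps most likely to fail:

1. Step 16. The aldehyde may be attacked on its other face (tether carbon C9 axial in the chair), or the two C8 epimers may form together, because the strain of the forming ten-membered ring competes with the chair preference. Fallback, setting out from 25: the closure is run as before and whatever material carries the 8R (8β) hydroxyl, the (1R,3S,6R,7R,8R,10R,4Z)-8-hydroxy-3,15-bis-O-TBS germacranolide F1, is not inverted but acylated with retention by acid 28 (DCC, DMAP, CH2Cl2, 0 °C). This returns to the route at 30, makes step 17 unnecessary for that material, and renders the sequence convergent for both C8 epimers.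

2. Step 17. The activated C8 oxygen may be lost by elimination toward C7 or C9, or substitution may not occur, because the carboxylate must approach C8 past the branched C7 inside the ring. Fallback, setting out from 27 (redox inversion in place of SN2): Dess–Martin oxidation (NaHCO3, CH2Cl2, 0 °C) gives the C8 ketone, (1R,3S,6R,7S,10R,4Z)-8-oxo-3,15-bis-O-TBS germacranolide F2. NaBH4 with CeCl3·7H2O in MeOH at −78 °C should deliver hydride to the carbonyl face flanked by H7 (anti to the C6–C7 ring bond) and give the 8R alcohol F1. Steglich acylation of F1 with 28 (DCC, DMAP) returns to the route at 30.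

3. Step 9. Facial selectivity of the alkenylchromium addition to the C3 aldehyde may be poor, because ligand control can be mismatched with the neighbouring oxirane. Fallback, setting out from 16 and 8: ligand-free coupling (CrCl2, NiCl2 cat., DMSO–THF, rt) gives 18 together with its 3R epimer, the (1R,3R,6S,10R,4Z)-3-hydroxy seco-chain F3. Dess–Martin oxidation of the mixture (NaHCO3, CH2Cl2, 0 °C) converges both epimers to the (1R,6S,10R,4Z)-3-oxo seco-chain (enone) F4. Reduction with (R)-2-methyl-CBS-oxazaborolidine and catecholborane (toluene, −78 °C; the α-branched alkenyl group acting as the large substituent) should give the 3S alcohol and return to the route at 18.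

Further compounds

F1 | step 16 | (1R,3S,6R,7R,8R,10R,4Z)-8-hydroxy-3,15-bis-O-TBS germacranolide (C8 epimer of 27) | C=C1C(=O)O[C@@H]2/C=C(/CO[Si](C)(C)C(C)(C)C)[C@@H](O[Si](C)(C)C(C)(C)C)C[C@H]3O[C@]3(C)C[C@@H](O)[C@@H]12
F2 | step 17 | (1R,3S,6R,7S,10R,4Z)-8-oxo-3,15-bis-O-TBS germacranolide | C=C1C(=O)O[C@@H]2/C=C(/CO[Si](C)(C)C(C)(C)C)[C@@H](O[Si](C)(C)C(C)(C)C)C[C@H]3O[C@]3(C)CC(=O)[C@@H]12
F3 | step 9 | (1R,3R,6S,10R,4Z)-3-hydroxy seco-chain (C3 epimer of 18) | C=C[C@H](O[Si](CC)(CC)CC)/C=C(/CO[Si](C)(C)C(C)(C)C)[C@H](O)C[C@H]1O[C@]1(C)CCOCc2ccc(OC)cc2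
F4 | step 9 | (1R,6S,10R,4Z)-3-oxo seco-chain (enone) | C=C[C@H](O[Si](CC)(CC)CC)/C=C(/CO[Si](C)(C)C(C)(C)C)C(=O)C[C@H]1O[C@]1(C)CCOCc2ccc(OC)cc2
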